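**Retrosynthetic overview**

- The route rests on central ring C: a phloroglucinol whose O1 carries ring B and whose C4 oxygen, flanked by the free C3 and C5 hydroxyls, carries ring D. These six carbons and four oxygens are those of a 4-aryloxy-6-(aryloxymethyl)-2-pyrone, so ring C is made by isomerising that pyrone, the exocyclic OCH2 carbon bonding to the lactone carbonyl carbon.
- The pyrone comes from triacetic acid lactone via its 4-bromo-6-bromomethyl derivative. The D-E phenol enters by SN2 at the CH2Br group and the A-B phenol by addition–elimination at C4, so neither crowded ether of ring C needs an arylation.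
- Each diaryl ether phenol comes from copper-catalysed O-arylation of a trimethoxyphenol with an ortho-bromobenzaldehyde, followed by Baeyer–Villiger conversion of CHO into OH.
- Rings A, B, D and E are bought as arenes. Ring C is the only ring formed, and it is formed last; BBr3 then cleaves the eleven methyl ethers.

Key step: step 11

Remark: the target has no stereocentre. The five starting materials (compounds 1, 3, 7, 10 and 14) are taken as catalogue chemicals.

**Route**

Step 1
Reactants: 1 3,4,5-trimethoxybenzaldehyde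
Product: 2 2-bromo-3,4,5-trimethoxybenzaldehyde
Conditions: NBS, CHCl3, reflux
Reagents that add atoms: N-bromosuccinimide O=C1CCC(=O)N1Br
Why: Electrophilic aromatic bromination; the two free ring positions are equivalent and activated by ortho and para methoxy groups, so monobromination next to the formyl group should be clean.

Step 2
Reactants: 2 2-bromo-3,4,5-trimethoxybenzaldehyde; 3 3,4,5-trimethoxyphenol
Product: 4 3,4,5-trimethoxy-2-(3,4,5-trimethoxyphenoxy)benzaldehyde
Conditions: CuI (cat.), picolinic acid (cat.), K3PO4, DMSO, 90 °C, argon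
Reagents that add atoms: none
Why: Ullmann-type copper-catalysed O-arylation; the ortho formyl group activates the C–Br bond toward monovalent copper, and phenol 3 has no ortho substituent.

Step 3
Reactants: 4 3,4,5-trimethoxy-2-(3,4,5-trimethoxyphenoxy)benzaldehyde
Product: 6 3,4,5-trimethoxy-2-(3,4,5-trimethoxyphenoxy)phenol, via aryl formate 5 (not isolated)
Conditions: mCPBA, CH2Cl2, 0 °C → rt; then K2CO3 (cat.), MeOH, rt
Reagents that add atoms: 3-chloroperoxybenzoic acid OOC(=O)c1cccc(Cl)c1
Why: Baeyer–Villiger (Dakin-type) oxidation; the aryl group with ortho-aryloxy and para-methoxy donors migrates in preference to hydride, and the labile formate is removed by methanolysis.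

Step 4
Reactants: 7 1-bromo-3,5-dimethoxybenzene
Product: 9 2-bromo-4,6-dimethoxybenzaldehyde, via iminium salt 8 (not isolated)
Conditions: POCl3, DMF, 0 → 90 °C; then H2O
Reagents that add atoms: N,N-dimethylformamide CN(C)C=O; water O
Why: Vilsmeier–Haack formylation; the chloroiminium ion should attack the position para to one methoxy and ortho to the other in preference to the more crowded site between the two methoxy groups, and the minor 4-bromo-2,6-dimethoxy isomer should be separable.

Step 5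
Reactants: 9 2-bromo-4,6-dimethoxybenzaldehyde; 10 2,4,6-trimethoxyphenol
Product: 11 2,4-dimethoxy-6-(2,4,6-trimethoxyphenoxy)benzaldehyde
Conditions: CuI (cat.), picolinic acid (cat.), K3PO4, DMSO, 90 °C, argon
Reagents that add atoms: none
Why: Ullmann-type O-arylation as in step 2; the bromide has only the activating formyl group ortho to it, and the picolinate ligand is suited to doubly ortho-substituted, electron-rich phenols.

Step 6
Reactants: 11 2,4-dimethoxy-6-(2,4,6-trimethoxyphenoxy)benzaldehyde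
Product: 13 2,4-dimethoxy-6-(2,4,6-trimethoxyphenoxy)phenol, via aryl formate 12 (not isolated)
Conditions: mCPBA, CH2Cl2, 0 °C → rt; then K2CO3 (cat.), MeOH, rt
Reagents that add atoms: 3-chloroperoxybenzoic acid OOC(=O)c1cccc(Cl)c1
Why: Baeyer–Villiger oxidation and methanolysis as in step 3; ortho-methoxy, ortho-aryloxy and para-methoxy donors make aryl migration strongly favoured.

Step 7
Reactants: 14 triacetic acid lactone (4-hydroxy-6-methyl-2H-pyran-2-one)
Product: 15 4-bromo-6-methyl-2H-pyran-2-one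
Conditions: P2O5, n-Bu4NBr, toluene, 100 °C
Reagents that add atoms: tetrabutylammonium bromide CCCC[N+](CCCC)(CCCC)CCCC.[Br-]
Why: Dehydrative bromination of a vinylogous acid; phosphorylation of the 4-hydroxyl followed by addition–elimination of bromide at C4 is an established route from 4-hydroxy-2-pyrones to 4-bromo-2-pyrones.

Step 8
Reactants: 15 4-bromo-6-methyl-2H-pyran-2-one
Product: 16 4-bromo-6-(bromomethyl)-2H-pyran-2-one
Conditions: NBS, AIBN (cat.), PhCF3, reflux
Reagents that add atoms: N-bromosuccinimide O=C1CCC(=O)N1Br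
Why: Wohl–Ziegler radical bromination; hydrogen abstraction from the 6-methyl group gives a radical delocalised into the pyrone, and the electron-poor 4-bromopyrone should resist electrophilic bromination at C3.

Step 9
Reactants: 16 4-bromo-6-(bromomethyl)-2H-pyran-2-one; 6 3,4,5-trimethoxy-2-(3,4,5-trimethoxyphenoxy)phenol
Product: 17 4-bromo-6-{[3,4,5-trimethoxy-2-(3,4,5-trimethoxyphenoxy)phenoxy]methyl}-2H-pyran-2-one
Conditions: K2CO3, acetone, 0 °C → rt
Reagents that add atoms: none
Why: Williamson ether synthesis; the primary allylic bromide (a vinylogous α-halo ester) should undergo SN2 displacement at 0 °C much faster than the phenoxide adds to C4, so one equivalent of 6 should leave the ring bromide in place.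

Step 10
Reactants: 17 4-bromo-6-{[3,4,5-trimethoxy-2-(3,4,5-trimethoxyphenoxy)phenoxy]methyl}-2H-pyran-2-one; 13 2,4-dimethoxy-6-(2,4,6-trimethoxyphenoxy)phenol
Product: 18 4-[2,4-dimethoxy-6-(2,4,6-trimethoxyphenoxy)phenoxy]-6-{[3,4,5-trimethoxy-2-(3,4,5-trimethoxyphenoxy)phenoxy]methyl}-2H-pyran-2-one
Conditions: Cs2CO3, DMF, rt → 50 °C, argon
Reagents that add atoms: none
Why: Addition–elimination (vinylogous acyl substitution) at C4 of the 4-bromo-2-pyrone; the phenoxide adds to the β-carbon of the unsaturated lactone and bromide is expelled, while the carbonate base is too weak to deprotonate the aryloxymethyl group.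

Step 11
Reactants: 18 4-[2,4-dimethoxy-6-(2,4,6-trimethoxyphenoxy)phenoxy]-6-{[3,4,5-trimethoxy-2-(3,4,5-trimethoxyphenoxy)phenoxy]methyl}-2H-pyran-2-one
Product: 21 5-[2,4-dimethoxy-6-(2,4,6-trimethoxyphenoxy)phenoxy]-2-[3,4,5-trimethoxy-2-(3,4,5-trimethoxyphenoxy)phenoxy]benzene-1,3-diol, via potassium pyranolate 19 (not isolated), via ketene enolate 20 (not isolated)
Conditions: KN(SiMe3)2 (2.5 equiv), THF, slow addition of 18 to the base at −78 °C, then → rt, argon; AcOH quench
Reagents that add atoms: none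
Why: Proposed new method: KN(SiMe3)2 should remove a proton from the aryloxymethyl carbon to give the extended pyranolate 19, whose charge reaches pyrone C3; E1cB cleavage of the bond between the lactone carbon and the ring oxygen then unmasks a ketene joined through the cis C4=C5 bond to a potassium enolate (20), and the enolate carbon bonds to the ketene carbon. The closest known reactions are the alkoxide-induced isomerisation of 4-methoxy-6-methyl-2-pyrone to 5-methoxyresorcinol and the 6π electrocyclisation of dienylketenes to phenols in benzannulation chemistry; the new element is the amide base, chosen because it cannot add to C4 and expel the A-B phenoxide as an alkoxide could. Ring C closes by a 6π electrocyclisation of the dienylketene (equally described as a 6-enolendo-exo-dig C-acylation), the cis geometry inherited from the pyrone ring holding the two termini within bonding distance. No stereocentre is formed. The step needs C- over O-acylation and unimolecular over bimolecular reaction: O-acylation only returns 19 and is reversible, whereas C-acylation is made irreversible by tautomerisation to the resorcinol dianion, and slow addition of 18 to excess base at −78 °C should keep neutral pyrone from meeting its own anion.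

Step 12
Reactants: 21 5-[2,4-dimethoxy-6-(2,4,6-trimethoxyphenoxy)phenoxy]-2-[3,4,5-trimethoxy-2-(3,4,5-trimethoxyphenoxy)phenoxy]benzene-1,3-diol
Product: 22 5-[2,4-dihydroxy-6-(2,4,6-trihydroxyphenoxy)phenoxy]-2-[3,4,5-trihydroxy-2-(3,4,5-trihydroxyphenoxy)phenoxy]benzene-1,3-diol (CNP0243665.0)
Conditions: BBr3 (excess), CH2Cl2, −78 °C → rt, argon; then degassed H2O
Reagents that add atoms: none
Why: Lewis-acid ether cleavage; BBr3 binds each methoxy oxygen and bromide attacks the methyl carbon by SN2, while the four diaryl ether oxygens offer no sp3 carbon and should stay intact.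

**Compound list**

1 | 3,4,5-trimethoxybenzaldehyde | COc1cc(C=O)cc(OC)c1OC | starting material
2 | 2-bromo-3,4,5-trimethoxybenzaldehyde | COc1cc(C=O)c(Br)c(OC)c1OC | intermediate
3 | 3,4,5-trimethoxyphenol | COc1cc(O)cc(OC)c1OC | starting material
4 | 3,4,5-trimethoxy-2-(3,4,5-trimethoxyphenoxy)benzaldehyde | COc1cc(Oc2c(C=O)cc(OC)c(OC)c2OC)cc(OC)c1OC | intermediate
5 | 3,4,5-trimethoxy-2-(3,4,5-trimethoxyphenoxy)phenyl formate | COc1cc(Oc2c(OC=O)cc(OC)c(OC)c2OC)cc(OC)c1OC | intermediate
6 | 3,4,5-trimethoxy-2-(3,4,5-trimethoxyphenoxy)phenol (D-E phenol) | COc1cc(Oc2c(O)cc(OC)c(OC)c2OC)cc(OC)c1OC | intermediate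
7 | 1-bromo-3,5-dimethoxybenzene | COc1cc(Br)cc(OC)c1 | starting material
8 | N-[(2-bromo-4,6-dimethoxyphenyl)methylidene]-N-methylmethanaminium dichlorophosphate | C[N+](C)=Cc1c(Br)cc(OC)cc1OC.[O-]P(=O)(Cl)Cl | intermediate
9 | 2-bromo-4,6-dimethoxybenzaldehyde | COc1cc(Br)c(C=O)c(OC)c1 | intermediate
10 | 2,4,6-trimethoxyphenol | COc1cc(OC)c(O)c(OC)c1 | starting material
11 | 2,4-dimethoxy-6-(2,4,6-trimethoxyphenoxy)benzaldehyde | COc1cc(OC)c(Oc2cc(OC)cc(OC)c2C=O)c(OC)c1 | intermediate
12 | 2,4-dimethoxy-6-(2,4,6-trimethoxyphenoxy)phenyl formate | COc1cc(OC)c(Oc2cc(OC)cc(OC)c2OC=O)c(OC)c1 | intermediate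
13 | 2,4-dimethoxy-6-(2,4,6-trimethoxyphenoxy)phenol (A-B phenol) | COc1cc(OC)c(Oc2cc(OC)cc(OC)c2O)c(OC)c1 | intermediate
14 | triacetic acid lactone (4-hydroxy-6-methyl-2H-pyran-2-one) | CC1=CC(O)=CC(=O)O1 | starting material
15 | 4-bromo-6-methyl-2H-pyran-2-one | CC1=CC(Br)=CC(=O)O1 | intermediate
16 | 4-bromo-6-(bromomethyl)-2H-pyran-2-one | BrCC1=CC(Br)=CC(=O)O1 | intermediate
17 | 4-bromo-6-{[3,4,5-trimethoxy-2-(3,4,5-trimethoxyphenoxy)phenoxy]methyl}-2H-pyran-2-one | O=C1C=C(Br)C=C(COc2cc(OC)c(OC)c(OC)c2Oc2cc(OC)c(OC)c(OC)c2)O1 | intermediate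
18 | 4-[2,4-dimethoxy-6-(2,4,6-trimethoxyphenoxy)phenoxy]-6-{[3,4,5-trimethoxy-2-(3,4,5-trimethoxyphenoxy)phenoxy]methyl}-2H-pyran-2-one | O=C1C=C(Oc2c(OC)cc(OC)cc2Oc2c(OC)cc(OC)cc2OC)C=C(COc2cc(OC)c(OC)c(OC)c2Oc2cc(OC)c(OC)c(OC)c2)O1 | intermediate
19 | potassium 4-(A-B aryloxy)-6-[(D-E aryloxy)methylidene]-6H-pyran-2-olate (extended enolate of 18) | [K+].[O-]C1=CC(Oc2c(OC)cc(OC)cc2Oc2c(OC)cc(OC)cc2OC)=CC(=COc2cc(OC)c(OC)c(OC)c2Oc2cc(OC)c(OC)c(OC)c2)O1 | intermediate
20 | potassium 4-(A-B aryloxy)-1-(D-E aryloxy)-6-oxohexa-1,3,5-trien-2-olate (ring-opened ketene enolate; ketene carbon and enolate carbon cis across the central C=C) | O=C=C/C(Oc1c(OC)cc(OC)cc1Oc1c(OC)cc(OC)cc1OC)=C\C([O-])=COc1cc(OC)c(OC)c(OC)c1Oc1cc(OC)c(OC)c(OC)c1.[K+] | intermediate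
21 | 5-[2,4-dimethoxy-6-(2,4,6-trimethoxyphenoxy)phenoxy]-2-[3,4,5-trimethoxy-2-(3,4,5-trimethoxyphenoxy)phenoxy]benzene-1,3-diol | COc1cc(OC)c(Oc2cc(OC)cc(OC)c2Oc2cc(O)c(Oc3cc(OC)c(OC)c(OC)c3Oc3cc(OC)c(OC)c(OC)c3)c(O)c2)c(OC)c1 | intermediate
22 | 5-[2,4-dihydroxy-6-(2,4,6-trihydroxyphenoxy)phenoxy]-2-[3,4,5-trihydroxy-2-(3,4,5-trihydroxyphenoxy)phenoxy]benzene-1,3-diol (CNP0243665.0) | Oc1cc(O)c(Oc2cc(O)cc(O)c2Oc2cc(O)c(Oc3cc(O)c(O)c(O)c3Oc3cc(O)c(O)c(O)c3)c(O)c2)c(O)c1 | target

**Step count**

Total: 12 steps. Longest linear sequence: 7 steps (1, 2, 3, 9, 10, 11, 12).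

**Steps most likely to fail**

1. Step 11 (proposed new method). Three things may go wrong. The pyranolate may survive without fragmenting to the ketene and simply return 18 on quench. Deprotonation may occur at a ring CH instead of the aryloxymethyl carbon. The anion may add to C4 of a second pyrone and expel the A-B phenoxide. The fallback is a known copper-arylation and Baeyer–Villiger iteration that builds the ethers of ring C on a bought arene; it sets out from 13 and rejoins the route at 22.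
   - Phenol 13 is coupled (CuI, picolinic acid, K3PO4, DMSO, 90 °C) with commercial 4-bromo-2,6-dimethoxybenzaldehyde to give 4-[2,4-dimethoxy-6-(2,4,6-trimethoxyphenoxy)phenoxy]-2,6-dimethoxybenzaldehyde F1.
   - mCPBA should convert this into 4-[2,4-dimethoxy-6-(2,4,6-trimethoxyphenoxy)phenoxy]-2,6-dimethoxyphenyl formate F2, and methanolysis (K2CO3, MeOH) into 4-[2,4-dimethoxy-6-(2,4,6-trimethoxyphenoxy)phenoxy]-2,6-dimethoxyphenol F3, which is ring C with its hindered oxygen free.
   - Separately, commercial 5-bromo-1,2,3-trimethoxybenzene is formylated (Cl2CHOMe, TiCl4, CH2Cl2, 0 °C; Rieche formylation) to 6-bromo-2,3,4-trimethoxybenzaldehyde F4.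
   - Copper-catalysed coupling of F3 with F4 under the same conditions should give 6-{4-[2,4-dimethoxy-6-(2,4,6-trimethoxyphenoxy)phenoxy]-2,6-dimethoxyphenoxy}-2,3,4-trimethoxybenzaldehyde F5.
   - Baeyer–Villiger oxidation gives 6-{4-[2,4-dimethoxy-6-(2,4,6-trimethoxyphenoxy)phenoxy]-2,6-dimethoxyphenoxy}-2,3,4-trimethoxyphenyl formate F6, and methanolysis gives 6-{4-[2,4-dimethoxy-6-(2,4,6-trimethoxyphenoxy)phenoxy]-2,6-dimethoxyphenoxy}-2,3,4-trimethoxyphenol F7.
   - F7 is arylated with commercial 5-iodo-1,2,3-trimethoxybenzene (CuI, picolinic acid, K3PO4, DMSO) to the tridecamethyl ether of 22 F8, which BBr3 under the conditions of step 12 should convert into 22.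

2. Step 10. Addition of the doubly ortho-substituted phenoxide at C4 may be slow, so that base-induced degradation of the aryloxymethyl pyrone, or attack at C6 with ring opening, competes. The fallback moves the addition–elimination to the simple methyl pyrone, which tolerates forcing conditions, and attaches the D-E phenol afterwards; it sets out from 15 and 13 and rejoins the route at 18.
   - 15 and 13 (Cs2CO3, DMF, 60–80 °C) should give 4-[2,4-dimethoxy-6-(2,4,6-trimethoxyphenoxy)phenoxy]-6-methyl-2H-pyran-2-one F9.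
   - Oxidation of the 6-methyl group with SeO2 (dioxane, sealed tube, 150 °C), as known for 4-methoxy-6-methyl-2-pyrone, gives 4-[2,4-dimethoxy-6-(2,4,6-trimethoxyphenoxy)phenoxy]-2-oxo-2H-pyran-6-carbaldehyde F10.
   - Luche reduction (NaBH4, CeCl3·7H2O, MeOH–THF, −40 °C) gives 4-[2,4-dimethoxy-6-(2,4,6-trimethoxyphenoxy)phenoxy]-6-(hydroxymethyl)-2H-pyran-2-one F11.
   - Mitsunobu etherification of F11 with 6 (PPh3, DIAD, THF, 0 °C → rt) should deliver 18.

3. Step 12. Cleavage of the eleven ethers may stop short and leave partly methylated polyphenols, and the pyrogallol-type rings D and E may oxidise in air during isolation. The fallback captures the polyphenol as a stable ester and releases it under acid; it sets out from 21 and rejoins the route at 22.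
   - After the BBr3 treatment and aqueous quench, the crude material is acetylated directly (Ac2O, pyridine, DMAP, rt) to the tridecaacetate of 22 F12, which is stable on silica; partly methylated acetates can be separated and resubmitted.
   - Acid-catalysed transesterification (HCl generated from AcCl, degassed MeOH, rt, argon) followed by evaporation should return 22 without exposing the free polyphenol to base.

**Further compounds**

F1 | step 11 | 4-[2,4-dimethoxy-6-(2,4,6-trimethoxyphenoxy)phenoxy]-2,6-dimethoxybenzaldehyde | COc1cc(OC)c(Oc2cc(OC)cc(OC)c2Oc2cc(OC)c(C=O)c(OC)c2)c(OC)c1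
F2 | step 11 | 4-[2,4-dimethoxy-6-(2,4,6-trimethoxyphenoxy)phenoxy]-2,6-dimethoxyphenyl formate | COc1cc(OC)c(Oc2cc(OC)cc(OC)c2Oc2cc(OC)c(OC=O)c(OC)c2)c(OC)c1
F3 | step 11 | 4-[2,4-dimethoxy-6-(2,4,6-trimethoxyphenoxy)phenoxy]-2,6-dimethoxyphenol | COc1cc(OC)c(Oc2cc(OC)cc(OC)c2Oc2cc(OC)c(O)c(OC)c2)c(OC)c1
F4 | step 11 | 6-bromo-2,3,4-trimethoxybenzaldehyde | COc1cc(Br)c(C=O)c(OC)c1OC
F5 | step 11 | 6-{4-[2,4-dimethoxy-6-(2,4,6-trimethoxyphenoxy)phenoxy]-2,6-dimethoxyphenoxy}-2,3,4-trimethoxybenzaldehyde | COc1cc(OC)c(Oc2cc(OC)cc(OC)c2Oc2cc(OC)c(Oc3cc(OC)c(OC)c(OC)c3C=O)c(OC)c2)c(OC)c1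
F6 | step 11 | 6-{4-[2,4-dimethoxy-6-(2,4,6-trimethoxyphenoxy)phenoxy]-2,6-dimethoxyphenoxy}-2,3,4-trimethoxyphenyl formate | COc1cc(OC)c(Oc2cc(OC)cc(OC)c2Oc2cc(OC)c(Oc3cc(OC)c(OC)c(OC)c3OC=O)c(OC)c2)c(OC)c1
F7 | step 11 | 6-{4-[2,4-dimethoxy-6-(2,4,6-trimethoxyphenoxy)phenoxy]-2,6-dimethoxyphenoxy}-2,3,4-trimethoxyphenol | COc1cc(OC)c(Oc2cc(OC)cc(OC)c2Oc2cc(OC)c(Oc3cc(OC)c(OC)c(OC)c3O)c(OC)c2)c(OC)c1
F8 | step 11 | tridecamethyl ether of 22 | COc1cc(OC)c(Oc2cc(OC)cc(OC)c2Oc2cc(OC)c(Oc3cc(OC)c(OC)c(OC)c3Oc3cc(OC)c(OC)c(OC)c3)c(OC)c2)c(OC)c1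
F9 | step 10 | 4-[2,4-dimethoxy-6-(2,4,6-trimethoxyphenoxy)phenoxy]-6-methyl-2H-pyran-2-one | CC1=CC(Oc2c(OC)cc(OC)cc2Oc2c(OC)cc(OC)cc2OC)=CC(=O)O1
F10 | step 10 | 4-[2,4-dimethoxy-6-(2,4,6-trimethoxyphenoxy)phenoxy]-2-oxo-2H-pyran-6-carbaldehyde | O=CC1=CC(Oc2c(OC)cc(OC)cc2Oc2c(OC)cc(OC)cc2OC)=CC(=O)O1
F11 | step 10 | 4-[2,4-dimethoxy-6-(2,4,6-trimethoxyphenoxy)phenoxy]-6-(hydroxymethyl)-2H-pyran-2-one | OCC1=CC(Oc2c(OC)cc(OC)cc2Oc2c(OC)cc(OC)cc2OC)=CC(=O)O1
F12 | step 12 | tridecaacetate of 22 | CC(=O)Oc1cc(OC(C)=O)c(Oc2cc(OC(C)=O)cc(OC(C)=O)c2Oc2cc(OC(C)=O)c(Oc3cc(OC(C)=O)c(OC(C)=O)c(OC(C)=O)c3Oc3cc(OC(C)=O)c(OC(C)=O)c(OC(C)=O)c3)c(OC(C)=O)c2)c(OC(C)=O)c1
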